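A small charge of catalyst, 1.0 mM against 0.10 M of starting material, works in a closed flask under held gas phase with 2.6 mM of added ligand beside it. Friday's run is this flask, followed to 50.0 s; Tuesday's run differs in its added ligand.

| setting | Friday's | Tuesday's | flask |
|---|---|---|---|
| starting material | 0.10 M | 0.10 M | 0.10 M |
| gas phase | 6.3 mM (held) | 6.3 mM (held) | 6.3 mM (held) |
| catalyst | 1 mM | 1 mM | 1.0 mM |
| added ligand | 2.6 mM | 3.9 mM | 2.6 mM |
| remark | the very flask that is asked about, followed so far | run made earlier |  |
| time |  |  | 3.0 min |

Friday's run (percent of the starting material charged)

| time / s | target / % | starting material / % |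
|---|---|---|
| 10.0 | 4.3 | 96.2 |
| 20.0 | 8.5 | 91.8 |
| 40.0 | 15.6 | 84.7 |
| 50.0 | 19.6 | 80.9 |

Tuesday's run (percent of the starting material charged)

| time / min | target / % | starting material / % |
|---|---|---|
| 0.833 | 11.5 | 88.7 |
| 1.50 | 20.0 | 80.3 |
| 2.50 | 30.3 | 69.0 |
| 3.00 | 34.3 | 64.0 |

(scatter of a reading: 0.3 percentage points)

- at the start none of the gas phase is in solution

- birch: doubling the transfer coefficient of the gas phase, all else as stated
- ash: doubling the saturation concentration of gas phase, all else as stated
- alder: doubling the amount of catalyst, all else as stated

- target at 3.0 min, in percent of the starting material charged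
- the change that raises the amount of target at 3.0 min, in percent of the starting material charged most ("none" if none brings more than 2 percentage points) (birch / ash / alder / none)
- amount of target at 3.0 min, in percent of the starting material charged, after alder

Take the main step first. With gas and catalyst steady it is pseudo-first-order in starting material, and Friday's last reading gives a constant of 0.254 min⁻¹. If every reacted molecule is target, that makes 53.4% at 3.0 min.

Now add the ligand and follow one metal: at any moment it is free or held. Guessing one ligand per metal leaves spare ligand, the added ligand minus the catalyst, competing for it. Tuesday's constant, 0.149 min⁻¹, lies 1.70 times below Friday's, for 1.50 times the added ligand but 1.81 times the spare ligand. The first-order constant times spare ligand per catalyst reads 0.407 min⁻¹ on Friday's run and 0.431 min⁻¹ on Tuesday's: this is the spare-ligand constant. It leaves this flask's number alone, since Friday's run has the same ligand, but it prices every change of charge.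

Then the rest. Friday's first reading, 4.3% against 4.15% from the constant, shows no lag, so birch promises little. Tuesday's balance at its last reading is short by 1.7 percentage points, a rough reading of target passing on at 0.0330 min⁻¹, which lowers this flask to 50.7%.

Alder leaves 0.600 mM of spare ligand, hence a constant of 1.36 min⁻¹ and 98.3% reacted. After the leak that is 90.9% target. Ash, if the rate goes with the first power of dissolved gas, reaches 78.3% reacted, less than alder. The reckoning therefore chooses alder.

The forecast gives 50.5%, alder and 70%, the last on the ground that “Over-reaction caps target near 70%”, and it parts from this reckoning on that number. The flask gives 52.1%, and alder brings 91.6%, a gain of 39 points against 24 points for ash and 0.2 points for birch.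

    gas phase ⇌ dissolved gas, rate k1*(csat - [dissolved gas]) (kL = 4.60 s⁻¹)
    target ⇌ isomer of the product (K = 0.780, k = 3.80 × 10⁻⁴ s⁻¹)
    starting material + dissolved gas + catalyst → catalyst + target (k = 20000 M⁻² s⁻¹)
    catalyst + added ligand ⇌ idle complex, settled at all times (K = 17000 M⁻¹)

Taken away, the joining of catalyst and added ligand to idle complex lifts target at 3.0 min from 52.1% to 94.0%, and 96.5% of the catalyst stands as idle complex in this flask. The spare-ligand constant carries that: alder multiplies Friday's constant by 5.35, beyond a doubling. In the neighbour with 2.5 × 10⁻⁴ M of catalyst, the same constant gives 0.0433 min⁻¹ and 12.2% target at 3.0 min; the computed flask holds 12.4%.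

The numbers in the tables were generated by integration with constants of no real substance; the scatter is artificial.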